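In a one-step world a catalyst comes back unchanged, substrate goes straight to target, and the books of the substrate, the limiting reagent here, balance at every reading. Test that picture on the north run, which is the flask asked about, followed so far.

- north: substrate 20 mM; acid 0.020 mM; the very flask that is asked about, followed so far
- flask: substrate 20 mM; acid 0.0200 mM; time 6.0 h

north run (percent of the substrate charged)

| time / h | substrate / % | target / % |
|---|---|---|
| 0.417 | 70 | 16 |
| 0.833 | 30 | 32 |
| 1.33 | 5 | 48 |
| 1.50 | 3 | 51 |
| 2.00 | 3 | 54 |
| 2.50 | 1 | 62 |
| 3.00 | 0 | 63 |

(readings scatter by 1.5 percentage points)

- acid is the free proton; pH is minus the decimal logarithm of its molar concentration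
- what has gone from substrate into another species counts as reacted, even if it can come back

* part of the substrate that has reacted at 6.0 h
* pH of the solution at 6.0 h

Open the ledger at 3.00 h. The first entry, free substrate, reads 0 %, so I commit to about 100 % reacted at 6.0 h. The second entry, target, reads 63 %. The remainder, 37.0 % of the charge or 7.40 mM, sits in something unseen, and it is far more than the acid charged. That entry seems to pay back: from 1.50 h on, the readings put target up by 12 percentage points and substrate down by 3 points.

Now count turnovers. The turnover count N, substrate charged per proton charged, is 1000, so one turnover in N that freed a proton adds as much acid as was charged.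

Does that happen? A pseudo-first-order constant, the logarithm of the substrate ratio per interval, should hold still as long as c(acid) does. It reads 0.855 h⁻¹ over the first interval, but 3.61 h⁻¹ from 0.833 h to 1.33 h, which is 4.21 times faster. Since that reading rises, I take c(acid) as growing by about that factor, with the scatter on the reading, and counting down from the pH of the charge I estimate a pH of about 4.08 or lower at 6.0 h.

The forecast gave 99.5 % reacted and pH 4.7, holding that the acid “acts as a catalyst and should be regenerated”. The flask gives 99.7 % and pH 3.05, which is lower than my estimate.

    substrate + acid → weak acid + acid + target (k = 170 L mol⁻¹ min⁻¹)
    weak acid ⇌ conjugate base + acid, settled at all times (K = 7.90 × 10⁻⁵ M)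
    substrate → weak acid + target (k = 8.63 × 10⁻⁴ min⁻¹)
    substrate + weak acid ⇌ idle adduct, settled at all times (K = 7700 L mol⁻¹)

The step with acid used substrate 4.0 times as fast as the step without it just after the start, and 170 times as fast at 6.00 h, when c(conjugate base) stood at 0.868 mM, a share of 4.34 % of the substrate charged. Multiply that share by N and add the charge itself, and you get 44.4 charges of acid against the 4439 % in this flask; in the neighbour charged with 34 mM, N is 1700, c(conjugate base) is 1.07 mM at 6.00 h, the same count gives 54.5 charges, and c(acid) stands at 5440 % of its own charge.

The data stem from a simulated flask for an exercise, noise included.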